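**Plan**
- Retrosynthesis: after removal of the O-benzyl and O-silyl groups, ring A is cut at C3a–C7a and C4–C5 with N2 restored between C5 and C7a, which gives a pyridazine carrying a tethered alkyne. The aryl ether bond O1–C7a is cut next (SNAr), then the chain bond C2–C3 (aldehyde plus allenylzinc).
- Enabling feature: C7a (O), C7 (OMe), C6 (H) and C5 (CO2Me) of ring A correspond to C6, C5, C4 and C3 of a pyridazine, and O1–C2–C3 is a three-atom tether to an alkyne that supplies C3a and C4.
- Forward order: C2–C3 is joined first (step 5), O1–C7a second (step 8), and ring A and the dihydrofuran ring arise together in step 9 by cycloaddition and loss of N2.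
- Stereochemistry: C3 comes from an (S)-propargylic mesylate (Noyori transfer hydrogenation) by chirality transfer through an allenylzinc. C2 comes from the anti-selective cyclic transition state of that addition. The anti alcohol becomes the trans-2,3 relation with no bond to either centre broken.

Key step: step 9

Assumption: the ynone reduction (alkynyl as the directing π-group) and the allenylzinc addition (anti SN2' palladation, retentive transmetallation, syn SE2' addition) are taken to follow their established stereochemical courses with this α-silyloxymethyl substrate.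

**Route**

Step 1
Reactants: 1 trimethylsilylacetylene; 2 (tert-butyldimethylsilyloxy)acetaldehyde
Product: 4 rac-1-[(tert-butyldimethylsilyl)oxy]-4-(trimethylsilyl)but-3-yn-2-ol, via lithium (trimethylsilyl)acetylide 3 (not isolated)
Conditions: n-BuLi, THF, −78 °C; then 2, −78 to 0 °C; aq NH4Cl
Reagents that add atoms: none
Why: 1,2-addition of a lithium acetylide to an aldehyde is reliable at low temperature, and the carbinol centre is formed racemic on purpose because step 2 removes it.

Step 2
Reactants: 4 rac-1-[(tert-butyldimethylsilyl)oxy]-4-(trimethylsilyl)but-3-yn-2-ol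
Product: 5 1-[(tert-butyldimethylsilyl)oxy]-4-(trimethylsilyl)but-3-yn-2-one
Conditions: MnO2 (activated, excess), CH2Cl2, rt
Reagents that add atoms: none
Why: activated MnO2 oxidises propargylic alcohols to ynones under neutral conditions that leave both silyl groups untouched.

Step 3
Reactants: 5 1-[(tert-butyldimethylsilyl)oxy]-4-(trimethylsilyl)but-3-yn-2-one
Product: 6 (S)-1-[(tert-butyldimethylsilyl)oxy]-4-(trimethylsilyl)but-3-yn-2-ol
Conditions: RuCl[(R,R)-TsDPEN](p-cymene) (1 mol %), i-PrOH, rt
Reagents that add atoms: none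
Why: Noyori asymmetric transfer hydrogenation of an ynone, in which the alkynyl group acts as the directing π-substituent so that the (R,R)-ligand should give the alcohol shown (its descriptor is S because CH2OSi outranks the alkynyl carbon).

Step 4
Reactants: 6 (S)-1-[(tert-butyldimethylsilyl)oxy]-4-(trimethylsilyl)but-3-yn-2-ol
Product: 7 (S)-1-[(tert-butyldimethylsilyl)oxy]-4-(trimethylsilyl)but-3-yn-2-yl methanesulfonate
Conditions: MsCl, Et3N, CH2Cl2, −78 to 0 °C
Reagents that add atoms: methanesulfonyl chloride CS(=O)(=O)Cl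
Why: O-sulfonylation of a secondary propargylic alcohol takes place at oxygen and leaves the stereocentre unchanged.

Step 5
Reactants: 7 (S)-1-[(tert-butyldimethylsilyl)oxy]-4-(trimethylsilyl)but-3-yn-2-yl methanesulfonate; 8 4-(benzyloxy)-3-methoxybenzaldehyde
Product: 10 (1S,2R)-1-[4-(benzyloxy)-3-methoxyphenyl]-2-{[(tert-butyldimethylsilyl)oxy]methyl}-4-(trimethylsilyl)but-3-yn-1-ol, via allenylzinc methanesulfonate 9 (not isolated)
Conditions: Pd(OAc)2 (5 mol %), PPh3 (5 mol %), Et2Zn (3 equiv), THF, −78 to −20 °C; aq NH4Cl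
Reagents that add atoms: none
Why: Marshall propargylation, in which zerovalent palladium displaces the mesylate in an anti SN2' sense, transmetallation to zinc with retention gives the (P)-allenylzinc 9, and its cyclic six-membered SE2' transition state forms the new C–C bond syn to zinc (transferring the mesylate chirality to C2 of the butynol as R) with the aryl group turned away from the CH2OSi group (setting the carbinol as S, the anti isomer, any minor syn isomer to be removed by chromatography).

Step 6
Reactants: 10 (1S,2R)-1-[4-(benzyloxy)-3-methoxyphenyl]-2-{[(tert-butyldimethylsilyl)oxy]methyl}-4-(trimethylsilyl)but-3-yn-1-ol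
Product: 11 (1S,2R)-1-[4-(benzyloxy)-3-methoxyphenyl]-2-{[(tert-butyldimethylsilyl)oxy]methyl}but-3-yn-1-ol
Conditions: K2CO3, MeOH, 0 °C to rt
Reagents that add atoms: none
Why: carbonate-mediated methanolysis of the alkynyl C–Si bond is selective over the primary TBS ether and the benzyl ether and frees the terminal alkyne that must become C4–H.

Step 7
Reactants: 12 3,6-dichloro-4-methoxypyridazine
Product: 13 methyl 6-chloro-5-methoxypyridazine-3-carboxylate
Conditions: Pd(OAc)2 (3 mol %), dppf (4 mol %), CO (5 bar), Et3N (1.5 equiv), MeOH, 60 °C, stopped at partial conversion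
Reagents that add atoms: carbon monoxide [C-]#[O+]; methanol CO
Why: palladium-catalysed alkoxycarbonylation of a chlorodiazine, in which oxidative addition is expected at the C6–Cl bond of 12 because the C3–Cl bond is flanked by the methoxy group, whose lone pair also enriches that carbon, while partial conversion guards against a second carbonylation.

Step 8
Reactants: 11 (1S,2R)-1-[4-(benzyloxy)-3-methoxyphenyl]-2-{[(tert-butyldimethylsilyl)oxy]methyl}but-3-yn-1-ol; 13 methyl 6-chloro-5-methoxypyridazine-3-carboxylate
Product: 15 methyl 6-{[(1S,2R)-1-[4-(benzyloxy)-3-methoxyphenyl]-2-{[(tert-butyldimethylsilyl)oxy]methyl}but-3-yn-1-yl]oxy}-5-methoxypyridazine-3-carboxylate, via sodium alkoxide 14 (not isolated)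
Conditions: NaH (1.05 equiv), THF, 0 °C; then added to 13, THF, 0 °C to rt
Reagents that add atoms: none
Why: nucleophilic aromatic substitution by addition–elimination, in which the remaining chloride of 13 lies α to a ring nitrogen and para to the ester-bearing carbon, so the preformed alkoxide should displace it at 0 °C with both stereocentres untouched.

Step 9
Reactants: 15 methyl 6-{[(1S,2R)-1-[4-(benzyloxy)-3-methoxyphenyl]-2-{[(tert-butyldimethylsilyl)oxy]methyl}but-3-yn-1-yl]oxy}-5-methoxypyridazine-3-carboxylate
Product: 17 methyl (2S,3R)-2-[4-(benzyloxy)-3-methoxyphenyl]-3-{[(tert-butyldimethylsilyl)oxy]methyl}-7-methoxy-2,3-dihydro-1-benzofuran-5-carboxylate, via bridged diazene cycloadduct 16 (not isolated)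
Conditions: 1,3,5-triisopropylbenzene (0.02 M, degassed), 200 °C, sealed tube
Reagents that add atoms: none
Why: the tethered terminal alkyne adds across C6 and C3 of the ester-activated pyridazine in an intramolecular inverse-electron-demand (4+2) cycloaddition to give the bridged adduct 16, which loses N2 by retro-(4+2) and is aromatic at once with no oxidation needed. The closest known reaction type is the intramolecular alkyne 1,2-diazine Diels–Alder reaction that gives indolines and 2,3-dihydrobenzofurans. The dihydrofuran ring closes as the five-membered tether ring of the cycloaddition through the C3a–C7a bond, and ring A is formed as the six-membered ring of the (4+2) step through C3a–C7a and C4–C5 and is aromatised by the cycloreversion. No stereocentre is created, since the bridgeheads of 16 vanish on loss of N2 and C2 and C3 are spectators, so the anti relation of 15 appears as the trans-2,3 relation. Regiochemistry is fixed by the three-atom tether, which lets the internal alkyne carbon reach only C6 and the terminal one only C3; the selectivity needed is cycloaddition ahead of thermal cleavage of the benzylic pyridazinyl ether, helped by the LUMO-lowering ester and by the two tether substituents that favour the folded conformer.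

Step 10
Reactants: 17 methyl (2S,3R)-2-[4-(benzyloxy)-3-methoxyphenyl]-3-{[(tert-butyldimethylsilyl)oxy]methyl}-7-methoxy-2,3-dihydro-1-benzofuran-5-carboxylate
Product: 18 methyl (2S,3R)-2-[4-(benzyloxy)-3-methoxyphenyl]-3-(hydroxymethyl)-7-methoxy-2,3-dihydro-1-benzofuran-5-carboxylate
Conditions: TBAF, AcOH, THF, 0 °C to rt
Reagents that add atoms: none
Why: fluoride cleaves the primary TBS ether, and the AcOH buffer keeps the methyl ester and the benzylic aryl ether away from basic fluoride while the phenol is still protected.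

Step 11
Reactants: 18 methyl (2S,3R)-2-[4-(benzyloxy)-3-methoxyphenyl]-3-(hydroxymethyl)-7-methoxy-2,3-dihydro-1-benzofuran-5-carboxylate
Product: 19 curlignan
Conditions: H2 (1 atm), 10% Pd/C, EtOAc, rt
Reagents that add atoms: none
Why: hydrogenolysis of the phenolic benzyl ether over Pd/C under neutral conditions should be faster than cleavage of the cyclic benzylic C2–O1 bond and does not touch the stereocentres.

**Compound list**

1 | trimethylsilylacetylene | C#C[Si](C)(C)C | starting material
2 | (tert-butyldimethylsilyloxy)acetaldehyde | O=CCO[Si](C)(C)C(C)(C)C | starting material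
3 | lithium (trimethylsilyl)acetylide | [Li]C#C[Si](C)(C)C | intermediate
4 | rac-1-[(tert-butyldimethylsilyl)oxy]-4-(trimethylsilyl)but-3-yn-2-ol | CC(C)(C)[Si](C)(C)OCC(O)C#C[Si](C)(C)C | intermediate
5 | 1-[(tert-butyldimethylsilyl)oxy]-4-(trimethylsilyl)but-3-yn-2-one | CC(C)(C)[Si](C)(C)OCC(=O)C#C[Si](C)(C)C | intermediate
6 | (S)-1-[(tert-butyldimethylsilyl)oxy]-4-(trimethylsilyl)but-3-yn-2-ol | CC(C)(C)[Si](C)(C)OC[C@@H](O)C#C[Si](C)(C)C | intermediate
7 | (S)-1-[(tert-butyldimethylsilyl)oxy]-4-(trimethylsilyl)but-3-yn-2-yl methanesulfonate | CC(C)(C)[Si](C)(C)OC[C@@H](OS(C)(=O)=O)C#C[Si](C)(C)C | intermediate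
8 | 4-(benzyloxy)-3-methoxybenzaldehyde (O-benzylvanillin) | COc1cc(C=O)ccc1OCc1ccccc1 | starting material
9 | (P)-{4-[(tert-butyldimethylsilyl)oxy]-1-(trimethylsilyl)buta-1,2-dien-1-yl}zinc methanesulfonate | CC(C)(C)[Si](C)(C)OCC([H])=[C@]=C([Zn]OS(C)(=O)=O)[Si](C)(C)C | intermediate
10 | (1S,2R)-1-[4-(benzyloxy)-3-methoxyphenyl]-2-{[(tert-butyldimethylsilyl)oxy]methyl}-4-(trimethylsilyl)but-3-yn-1-ol | O[C@H](c1ccc(OCc2ccccc2)c(OC)c1)[C@@H](CO[Si](C)(C)C(C)(C)C)C#C[Si](C)(C)C | intermediate
11 | (1S,2R)-1-[4-(benzyloxy)-3-methoxyphenyl]-2-{[(tert-butyldimethylsilyl)oxy]methyl}but-3-yn-1-ol | O[C@H](c1ccc(OCc2ccccc2)c(OC)c1)[C@@H](CO[Si](C)(C)C(C)(C)C)C#C | intermediate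
12 | 3,6-dichloro-4-methoxypyridazine | COc1cc(Cl)nnc1Cl | starting material
13 | methyl 6-chloro-5-methoxypyridazine-3-carboxylate | COC(=O)c1cc(OC)c(Cl)nn1 | intermediate
14 | sodium (1S,2R)-1-[4-(benzyloxy)-3-methoxyphenyl]-2-{[(tert-butyldimethylsilyl)oxy]methyl}but-3-yn-1-olate | [Na+].[O-][C@H](c1ccc(OCc2ccccc2)c(OC)c1)[C@@H](CO[Si](C)(C)C(C)(C)C)C#C | intermediate
15 | methyl 6-{[(1S,2R)-1-[4-(benzyloxy)-3-methoxyphenyl]-2-{[(tert-butyldimethylsilyl)oxy]methyl}but-3-yn-1-yl]oxy}-5-methoxypyridazine-3-carboxylate | COC(=O)c1cc(OC)c(nn1)O[C@H](c1ccc(OCc2ccccc2)c(OC)c1)[C@@H](CO[Si](C)(C)C(C)(C)C)C#C | intermediate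
16 | bridged (4+2) adduct of 15: a 2,3-diazabicyclo[2.2.2]octa-2,5,7-triene with CO2Me at one bridgehead, the tether oxygen at the other, OMe on the adjoining alkene carbon and the O–CH(Ar)–CH(CH2OTBS) chain closing the five-membered ring; bridgehead configuration left open, both forms give 17 | COC(=O)C12N=NC3(O[C@H](c4ccc(OCc5ccccc5)c(OC)c4)[C@@H](CO[Si](C)(C)C(C)(C)C)C3=C1)C(OC)=C2 | intermediate
17 | methyl (2S,3R)-2-[4-(benzyloxy)-3-methoxyphenyl]-3-{[(tert-butyldimethylsilyl)oxy]methyl}-7-methoxy-2,3-dihydro-1-benzofuran-5-carboxylate | COC(=O)c1cc(OC)c2c(c1)[C@H](CO[Si](C)(C)C(C)(C)C)[C@@H](c1ccc(OCc3ccccc3)c(OC)c1)O2 | intermediate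
18 | methyl (2S,3R)-2-[4-(benzyloxy)-3-methoxyphenyl]-3-(hydroxymethyl)-7-methoxy-2,3-dihydro-1-benzofuran-5-carboxylate | COC(=O)c1cc(OC)c2c(c1)[C@H](CO)[C@@H](c1ccc(OCc3ccccc3)c(OC)c1)O2 | intermediate
19 | curlignan, methyl (2S,3R)-2-(4-hydroxy-3-methoxyphenyl)-3-(hydroxymethyl)-7-methoxy-2,3-dihydro-1-benzofuran-5-carboxylate | COC(=O)c1cc(OC)c2c(c1)[C@H](CO)[C@@H](c1ccc(O)c(OC)c1)O2 | target

**Step count**

Total: 11 steps. Longest linear sequence: 10 steps (steps 1–6 and 8–11, from 1 and 2 to 19); step 7 is a one-step side branch.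

**Steps most likely to fail**

Step 9. At about 200 °C the electron-rich secondary benzylic pyridazinyl ether may ionise, or lose the pyridazinone by a retro-ene path, faster than the alkyne adds; return from an ion pair would also erode the configuration at C2. The fallback replaces the para donor by an acceptor for the thermal step; it sets out from 7 and comes back to the route at 19. Vanillin is sulfonylated (TsCl, Et3N, CH2Cl2) to 4-formyl-2-methoxyphenyl 4-methylbenzenesulfonate F1, which takes the place of 8 under the conditions of step 5 and should give the tosyl-protected anti alcohol F2. K2CO3 in MeOH gives the terminal alkyne F3, and NaH followed by 13 gives the pyridazinyl ether F4. Heating as in step 9 should then give the dihydrobenzofuran F5, whose benzylic C–O bond is far harder to ionise. TBAF/AcOH gives the primary alcohol F6, and Mg in MeOH at rt cleaves the aryl sulfonate to give 19.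

Step 7. Once the ester is in place the remaining chloride is more activated than either chloride of 12, so a second carbonylation or displacement by methanol may overtake the first; discrimination between the two C–Cl bonds in the oxidative addition may also be incomplete. The fallback introduces the carbon as a group that does not activate the ring and sets the oxidation level afterwards; it sets out from 12 and comes back at 13. Suzuki–Miyaura coupling of 12 with potassium vinyltrifluoroborate (PdCl2(dppf), K2CO3, dioxane/H2O, 80 °C) should give 3-chloro-6-ethenyl-4-methoxypyridazine F7 at the chloride remote from the methoxy group. Oxidative cleavage (RuCl3 cat., NaIO4, MeCN/EtOAc/H2O) gives 6-chloro-5-methoxypyridazine-3-carboxylic acid F8, and TMSCHN2 in MeOH/toluene gives 13.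

Step 8. The hindered secondary alkoxide may attack the methyl ester instead of the ring carbon next to the methoxy group, releasing methoxide that then consumes 13. The fallback forms the C–O bond by cross-coupling under a weak base, so that no free alkoxide is present; it sets out from 10 (with 13) and comes back at 15. Palladium-catalysed etherification of the silyl-protected alcohol 10 with 13 ([Pd(allyl)Cl]2, RockPhos, Cs2CO3, toluene, 80 °C) should give the C-silylated pyridazinyl ether F9, the silyl group keeping the alkyne out of the palladium chemistry. K2CO3 in MeOH at 0 °C then removes the alkynyl silyl group to give 15.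

**Further compounds**

F1 | step 9 | 4-formyl-2-methoxyphenyl 4-methylbenzenesulfonate | Cc1ccc(cc1)S(=O)(=O)Oc1ccc(C=O)cc1OC
F2 | step 9 | (1S,2R)-2-{[(tert-butyldimethylsilyl)oxy]methyl}-1-{3-methoxy-4-[(4-methylbenzenesulfonyl)oxy]phenyl}-4-(trimethylsilyl)but-3-yn-1-ol | O[C@H](c1ccc(OS(=O)(=O)c2ccc(C)cc2)c(OC)c1)[C@@H](CO[Si](C)(C)C(C)(C)C)C#C[Si](C)(C)C
F3 | step 9 | (1S,2R)-2-{[(tert-butyldimethylsilyl)oxy]methyl}-1-{3-methoxy-4-[(4-methylbenzenesulfonyl)oxy]phenyl}but-3-yn-1-ol | O[C@H](c1ccc(OS(=O)(=O)c2ccc(C)cc2)c(OC)c1)[C@@H](CO[Si](C)(C)C(C)(C)C)C#C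
F4 | step 9 | methyl 6-{[(1S,2R)-2-{[(tert-butyldimethylsilyl)oxy]methyl}-1-{3-methoxy-4-[(4-methylbenzenesulfonyl)oxy]phenyl}but-3-yn-1-yl]oxy}-5-methoxypyridazine-3-carboxylate | COC(=O)c1cc(OC)c(nn1)O[C@H](c1ccc(OS(=O)(=O)c2ccc(C)cc2)c(OC)c1)[C@@H](CO[Si](C)(C)C(C)(C)C)C#C
F5 | step 9 | methyl (2S,3R)-3-{[(tert-butyldimethylsilyl)oxy]methyl}-7-methoxy-2-{3-methoxy-4-[(4-methylbenzenesulfonyl)oxy]phenyl}-2,3-dihydro-1-benzofuran-5-carboxylate | COC(=O)c1cc(OC)c2c(c1)[C@H](CO[Si](C)(C)C(C)(C)C)[C@@H](c1ccc(OS(=O)(=O)c3ccc(C)cc3)c(OC)c1)O2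
F6 | step 9 | methyl (2S,3R)-3-(hydroxymethyl)-7-methoxy-2-{3-methoxy-4-[(4-methylbenzenesulfonyl)oxy]phenyl}-2,3-dihydro-1-benzofuran-5-carboxylate | COC(=O)c1cc(OC)c2c(c1)[C@H](CO)[C@@H](c1ccc(OS(=O)(=O)c3ccc(C)cc3)c(OC)c1)O2
F7 | step 7 | 3-chloro-6-ethenyl-4-methoxypyridazine | COc1cc(C=C)nnc1Cl
F8 | step 7 | 6-chloro-5-methoxypyridazine-3-carboxylic acid | COc1cc(C(=O)O)nnc1Cl
F9 | step 8 | methyl 6-{[(1S,2R)-1-[4-(benzyloxy)-3-methoxyphenyl]-2-{[(tert-butyldimethylsilyl)oxy]methyl}-4-(trimethylsilyl)but-3-yn-1-yl]oxy}-5-methoxypyridazine-3-carboxylate | COC(=O)c1cc(OC)c(nn1)O[C@H](c1ccc(OCc2ccccc2)c(OC)c1)[C@@H](CO[Si](C)(C)C(C)(C)C)C#C[Si](C)(C)C
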